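## Retrosynthetic overview

1. There is only one ring, the 18-membered lactam. It is opened at the two bonds nature is presumed to make: C3–N (aza-Michael) and C1(=O)–N (lactam).
2. This gives a C2-symmetric, inner-N-diacylated 3-5-3 tetraamine and an activated (2E,5Z)-tetradeca-2,5-dienoyl donor.
3. The thioester role is taken by an N-acyl (2R)-bornane-10,2-sultam. It steers the amine to the Cβ-si face (sets 3S) and is then expelled in the ring closure.
4. The dienoyl sultam comes from 4-bromocrotonoyl sultam and 1-decyne (Cu-catalysed allylic alkynylation, then Z-selective semihydrogenation).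
5. The diamine comes from cadaverine and 2 acrylonitrile, acylation with (S)-2-methylbutanoic acid, and nitrile hydrogenation. The ring is formed last, C3–N first and N–C1 second, in one flask.

Assumption: the SMILES is read as 3S at the ring stereocentre, S in both 2-methylbutanoyl groups and Z for the alkene. Fatty-acid numbering is used for the C14 unit (C1 = lactam C=O, C3 = stereocentre, C5=C6 = alkene).

## Route

Step 1
Reactants: 1 pentane-1,5-diamine (cadaverine); 2 acrylonitrile
Product: 3 N,N'-bis(2-cyanoethyl)pentane-1,5-diamine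
Conditions: 2 (2.05 equiv), MeOH, 0 °C → rt, 16 h
Reagents that add atoms: none
Why: Double aza-Michael addition (cyanoethylation), in which each primary amine adds once and the resulting β-cyanoethyl secondary amine is too deactivated and hindered to add again at rt; no stereocentre is formed.

Step 2
Reactants: 3 N,N'-bis(2-cyanoethyl)pentane-1,5-diamine; 4 (S)-2-methylbutanoic acid
Product: 5 N,N'-bis(2-cyanoethyl)-N,N'-bis[(2S)-2-methylbutanoyl]pentane-1,5-diamine
Conditions: 4 (2.3 equiv), DIC (2.4 equiv), HOBt (0.5 equiv), CH2Cl2, 0 °C → rt, 16 h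
Reagents that add atoms: none
Why: Carbodiimide/HOBt amide coupling, in which only the two secondary amines can be acylated because the nitriles mask the future primary amines; both acyl stereocentres are bought with 4 and survive because the base-free active ester of a simple α-alkyl acid has no ketene or oxazolone pathway.

Step 3
Reactants: 5 N,N'-bis(2-cyanoethyl)-N,N'-bis[(2S)-2-methylbutanoyl]pentane-1,5-diamine
Product: 6 N,N'-bis(3-aminopropyl)-N,N'-bis[(2S)-2-methylbutanoyl]pentane-1,5-diamine (C2-symmetric)
Conditions: H2 (5 bar), Raney Ni, 7 M NH3/MeOH, rt, 12 h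
Reagents that add atoms: none
Why: Heterogeneous nitrile hydrogenation, in which NH3 suppresses secondary-amine formation and the tertiary amides with their α-stereocentres are inert.

Step 4
Reactants: 7 (E)-4-bromobut-2-enoic acid; 8 (2R)-bornane-10,2-sultam [(1S)-(−)-2,10-camphorsultam, (3aS,6R,7aR)]
Product: 11 N-[(2E)-4-bromobut-2-enoyl]-(2R)-bornane-10,2-sultam, via (E)-4-bromobut-2-enoyl chloride 9 (not isolated), via sodium sultamide 10 (not isolated)
Conditions: (a) 7, (COCl)2 (1.1 equiv), DMF (cat.), CH2Cl2, 0 °C → rt, evaporate; (b) 8, NaH (1.05 equiv), toluene, 0 °C → rt; (c) 10 added to 9, toluene, −20 → 0 °C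
Reagents that add atoms: oxalyl chloride, ClC(=O)C(=O)Cl (gives the Cl of 9 only); sodium hydride, [Na+].[H-] (gives the Na of 10 only)
Why: Acid chloride formation followed by N-acylation of the sultam anion, with inverse addition at low temperature so that the acyl chloride reacts far faster than the allylic bromide; the E-alkene is retained and the auxiliary stereocentres are bought.

Step 5
Reactants: 11 N-[(2E)-4-bromobut-2-enoyl]-(2R)-bornane-10,2-sultam; 12 dec-1-yne
Product: 13 N-[(2E)-tetradec-2-en-5-ynoyl]-(2R)-bornane-10,2-sultam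
Conditions: 12 (1.3 equiv), CuI (10 mol %), n-Bu4NI (10 mol %), K2CO3 (1.5 equiv), DMF, 0 °C → rt, 12 h
Reagents that add atoms: none
Why: Copper-catalysed allylic alkynylation (a monovalent copper acetylide displaces the primary allylic halide in SN2 fashion), a coupling established for 4-bromocrotonates; the carbonate is mild enough to leave the skipped enyne and the E-enoyl unit in place.

Step 6
Reactants: 13 N-[(2E)-tetradec-2-en-5-ynoyl]-(2R)-bornane-10,2-sultam
Product: 14 N-[(2E,5Z)-tetradeca-2,5-dienoyl]-(2R)-bornane-10,2-sultam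
Conditions: H2 (1 atm, stopped at 1.0 equiv), Pd/CaCO3 poisoned with Pb(OAc)2 (Lindlar catalyst), quinoline, EtOAc/hexane, 0 °C
Reagents that add atoms: none
Why: Lindlar semihydrogenation, in which syn delivery of H2 to the alkyne sets the 5Z geometry and the alkyne binds the poisoned Pd much more strongly than the hindered conjugated C2=C3 bond.

Step 7
Reactants: 6 N,N'-bis(3-aminopropyl)-N,N'-bis[(2S)-2-methylbutanoyl]pentane-1,5-diamine; 14 N-[(2E,5Z)-tetradeca-2,5-dienoyl]-(2R)-bornane-10,2-sultam
Product: 17 (4S)-9,15-bis[(2S)-2-methylbutanoyl]-4-[(2Z)-undec-2-en-1-yl]-1,5,9,15-tetraazacyclooctadecan-2-one (CNP0302576.1), via (3S)-aza-Michael adduct 15 (not isolated), via 1-acyl-1,2,4-triazole 16 (not isolated)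
Conditions: (a) 14 added over 1 h to 6 (1.5 equiv), CH2Cl2 (0.3 M), 0 °C → rt, 36 h; (b) diluted into MeCN (0.5 mM), 1,2,4-triazole (50 mM), DBU (20 mM), 50 °C, 48 h; excess 6 and freed 8 recovered
Reagents that add atoms: 1H-1,2,4-triazole, c1nc[nH]n1 (its ring is carried by 16 only and is released again)
Why: Proposed new method: tandem aza-Michael addition/auxiliary-expelling macrolactamisation in which the acyl sultam stands in for the natural acyl thioester: either NH2 of 6 (the two ends are homotopic, so none needs differentiating) adds to C3 of 14 through the s-cis, C=O/SO2-anti rotamer on the face turned away from the pseudo-axial sulfonyl oxygen (Cα-re/Cβ-si for the (2R)-sultam, the same face the chelated rotamer exposes), which fixes C3 as S; saturation of the enoyl unit then turns the carbonyl into an N-alkyl-N-acylsulfonamide acyl donor, triazolide carries the acyl group out of the hindered sultam as 16, and at 0.5 mM the remaining NH2 closes the 18-membered lactam while the hindered secondary amine could only form a four-membered ring; the closest known reaction types are face-selective thermal additions and thiolate conjugate additions to N-enoylbornanesultams, hydroxylamine conjugate addition/cyclisation on enoyl imide templates that expel the template, cyclative aminolysis of N-alkylated acylsulfonamide safety-catch linkers, and triazole-anion-catalysed aminolysis.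

## Compound list

1 | pentane-1,5-diamine (cadaverine) | NCCCCCN | starting material
2 | acrylonitrile | C=CC#N | starting material
3 | N,N'-bis(2-cyanoethyl)pentane-1,5-diamine | N#CCCNCCCCCNCCC#N | intermediate
4 | (S)-2-methylbutanoic acid | CC[C@H](C)C(=O)O | starting material
5 | N,N'-bis(2-cyanoethyl)-N,N'-bis[(2S)-2-methylbutanoyl]pentane-1,5-diamine | N#CCCN(C(=O)[C@@H](C)CC)CCCCCN(C(=O)[C@@H](C)CC)CCC#N | intermediate
6 | N,N'-bis(3-aminopropyl)-N,N'-bis[(2S)-2-methylbutanoyl]pentane-1,5-diamine | NCCCN(C(=O)[C@@H](C)CC)CCCCCN(C(=O)[C@@H](C)CC)CCCN | intermediate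
7 | (E)-4-bromobut-2-enoic acid | OC(=O)/C=C/CBr | starting material
8 | (2R)-bornane-10,2-sultam | CC1(C)[C@@H]2CC[C@]13CS(=O)(=O)N[C@@H]3C2 | starting material
9 | (E)-4-bromobut-2-enoyl chloride | ClC(=O)/C=C/CBr | intermediate
10 | sodium (2R)-bornane-10,2-sultamide | CC1(C)[C@@H]2CC[C@]13CS(=O)(=O)[N-][C@@H]3C2.[Na+] | intermediate
11 | N-[(2E)-4-bromobut-2-enoyl]-(2R)-bornane-10,2-sultam | CC1(C)[C@@H]2CC[C@]13CS(=O)(=O)N(C(=O)/C=C/CBr)[C@@H]3C2 | intermediate
12 | dec-1-yne | CCCCCCCCC#C | starting material
13 | N-[(2E)-tetradec-2-en-5-ynoyl]-(2R)-bornane-10,2-sultam | CC1(C)[C@@H]2CC[C@]13CS(=O)(=O)N(C(=O)/C=C/CC#CCCCCCCCC)[C@@H]3C2 | intermediate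
14 | N-[(2E,5Z)-tetradeca-2,5-dienoyl]-(2R)-bornane-10,2-sultam | CC1(C)[C@@H]2CC[C@]13CS(=O)(=O)N(C(=O)/C=C/C/C=C\CCCCCCCC)[C@@H]3C2 | intermediate
15 | (3S,5Z)-3-amino-tetradec-5-enoyl sultam whose C3 nitrogen is one terminal N of 6, other NH2 free | CC1(C)[C@@H]2CC[C@]13CS(=O)(=O)N(C(=O)C[C@H](C/C=C\CCCCCCCC)NCCCN(C(=O)[C@@H](C)CC)CCCCCN(C(=O)[C@@H](C)CC)CCCN)[C@@H]3C2 | intermediate
16 | the corresponding 1-acyl-1,2,4-triazole (sultam of 15 replaced by 1,2,4-triazol-1-yl) | O=C(n1cncn1)C[C@H](C/C=C\CCCCCCCC)NCCCN(C(=O)[C@@H](C)CC)CCCCCN(C(=O)[C@@H](C)CC)CCCN | intermediate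
17 | (4S)-9,15-bis[(2S)-2-methylbutanoyl]-4-[(2Z)-undec-2-en-1-yl]-1,5,9,15-tetraazacyclooctadecan-2-one (CNP0302576.1) | CCCCCCCC/C=C\C[C@H]1CC(=O)NCCCN(C(=O)[C@@H](C)CC)CCCCCN(C(=O)[C@@H](C)CC)CCCN1 | target

## Step count

- Total step count: 7.
- Longest linear sequence: 4 (steps 1, 2, 3, 7 or steps 4, 5, 6, 7).

## Steps most likely to fail

**Step 7 (highest risk).**
- The amine may shift the skipped diene into conjugation before it adds.
- Facial control may be imperfect.
- 2:1 adducts and oligomers cost material.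
- The hindered sultam may leave slowly.

Fallback, setting out from 6 and coming back at 17: the two bond formations are uncoupled and the ring is closed by a conventional activated-acid macrolactamisation. Slow addition of Boc2O (0.5 equiv) to 6 gives the mono-Boc diamine F1. Its single free NH2 adds to 14, so no bis-adduct can form, and this gives the Boc-protected β-amino acyl sultam F2. F2 is isolated so that the minor C3 epimer can be removed by chromatography or crystallisation. LiOH in THF/H2O removes the auxiliary to give the N-Boc amino acid F3. CF3CO2H/CH2Cl2 then gives the seco-amino acid F4. F4 is cyclised with pentafluorophenyl diphenylphosphinate and i-Pr2NEt in DMF at 1 mM to 17.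

**Step 5.** Product 13 has C4–H bonds that are both propargylic and vinylogous to the imide, so K2CO3/DMF may isomerise it to a vinylallene or conjugated enyne, or attack the imide.

Fallback, setting out from 12 and coming back at 14: the auxiliary is attached last instead of first. Dec-1-yne is coupled under the same CuI catalysis with commercial methyl (E)-4-bromobut-2-enoate, the less acidic substrate for which this coupling is best documented. This gives methyl (E)-tetradec-2-en-5-ynoate F5. Semihydrogenation over Pd/CaCO3 poisoned with Pb(OAc)2 gives methyl (2E,5Z)-tetradeca-2,5-dienoate F6. AlMe3-mediated acylation of 8 (dimethylaluminium sultamide, toluene, 50 °C) with F6 gives 14.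

**Step 6.** The activated C2=C3 bond of the enoyl sultam may be reduced as well, or the new alkene may drift from Z to E.

Fallback, setting out from 13 and coming back at 17: the alkyne is carried through the ring closure and reduced only when no conjugated alkene is left. Under the conditions of step 7, 13 and 6 give the alkynyl aza-Michael adduct F7, then the alkynyl acyl triazole F8, then the 5,6-didehydro macrolactam F9. The isolated alkyne of F9 is then semihydrogenated (H2, Pd/CaCO3 poisoned with Pb(OAc)2, quinoline) to 17.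

## Further compounds

F1 | step 7 | mono-N-Boc derivative of 6 | CC(C)(C)OC(=O)NCCCN(C(=O)[C@@H](C)CC)CCCCCN(C(=O)[C@@H](C)CC)CCCN
F2 | step 7 | (3S)-aza-Michael adduct of F1 with 14 (Boc-protected acyl sultam) | CC1(C)[C@@H]2CC[C@]13CS(=O)(=O)N(C(=O)C[C@H](C/C=C\CCCCCCCC)NCCCN(C(=O)[C@@H](C)CC)CCCCCN(C(=O)[C@@H](C)CC)CCCNC(=O)OC(C)(C)C)[C@@H]3C2
F3 | step 7 | (3S,5Z)-N-Boc seco-amino acid | OC(=O)C[C@H](C/C=C\CCCCCCCC)NCCCN(C(=O)[C@@H](C)CC)CCCCCN(C(=O)[C@@H](C)CC)CCCNC(=O)OC(C)(C)C
F4 | step 7 | (3S,5Z)-seco-amino acid | OC(=O)C[C@H](C/C=C\CCCCCCCC)NCCCN(C(=O)[C@@H](C)CC)CCCCCN(C(=O)[C@@H](C)CC)CCCN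
F5 | step 5 | methyl (E)-tetradec-2-en-5-ynoate | CCCCCCCCC#CC/C=C/C(=O)OC
F6 | step 5 | methyl (2E,5Z)-tetradeca-2,5-dienoate | CCCCCCCC/C=C\C/C=C/C(=O)OC
F7 | step 6 | (3S)-aza-Michael adduct of 6 with 13 (alkynyl acyl sultam) | CC1(C)[C@@H]2CC[C@]13CS(=O)(=O)N(C(=O)C[C@H](CC#CCCCCCCCC)NCCCN(C(=O)[C@@H](C)CC)CCCCCN(C(=O)[C@@H](C)CC)CCCN)[C@@H]3C2
F8 | step 6 | the corresponding alkynyl 1-acyl-1,2,4-triazole | O=C(n1cncn1)C[C@H](CC#CCCCCCCCC)NCCCN(C(=O)[C@@H](C)CC)CCCCCN(C(=O)[C@@H](C)CC)CCCN
F9 | step 6 | (4S)-9,15-bis[(2S)-2-methylbutanoyl]-4-(undec-2-yn-1-yl)-1,5,9,15-tetraazacyclooctadecan-2-one | CCCCCCCCC#CC[C@H]1CC(=O)NCCCN(C(=O)[C@@H](C)CC)CCCCCN(C(=O)[C@@H](C)CC)CCCN1
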